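**Plan**
- Retrosynthesis: the tert-butyl ether is cut back to the free 2-OH. The quinone ring is then opened at the bond between the C(OMe) carbon and its neighbouring carbonyl carbon, and the two carbonyl carbons are rejoined, giving a 4-hydroxy-4-(methoxyethynyl)cyclobutenone. Further cuts: the carbinol–alkyne bond (methoxyacetylide + cyclobutenedione), the ring–CH2 bond (β-oxido alkyllithium + di-tert-butyl squarate), and C3–C4 of the side chain (decyl Grignard + (R)-epichlorohydrin).
- Enabling feature: in this 2,5-dioxygenated 1,4-benzoquinone the two carbonyl carbons are para, the C(alkyl)=C(OH) pair is the C=C of a squarate-derived four-membered ring, and the CH=C(OMe) pair is a two-carbon unit with one hydrogen, i.e. an alkoxyalkyne.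
- Forward: the side chain is made first (step 1), attached to the four-membered ring (steps 2–4), the alkyne is added (step 6), the four-membered ring is expanded by two carbons to the six-membered quinone ring (step 7), and the hydroxyl is unmasked (step 8).
- Stereochemistry: the single stereocentre comes from (R)-epichlorohydrin; no bond to it is made or broken afterwards.

Key step: step 7

Remark: di-tert-butyl squarate (4) is taken as a catalogue compound; 6, 7 and 13 are carried as epimer mixtures at the ring carbinol carbon, which later becomes a carbonyl carbon.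

Step 1
Reactants: 1 decylmagnesium bromide; 2 (R)-epichlorohydrin
Product: 3 (2R)-1-chlorotridecan-2-ol
Conditions: CuI (10 mol%), THF–Et2O, −40 to 0 °C; then 1 M HCl
Reagents that add atoms: none
Why: Copper-catalysed Grignard opening of a terminal epoxide (SN2 at the unsubstituted epoxide carbon, faster than chloride displacement) should give the chlorohydrin, and the stereocentre of 2 is not a reacting centre, so it is carried over as (R).

Step 2
Reactants: 3 (2R)-1-chlorotridecan-2-ol; 4 di-tert-butyl squarate (3,4-di-tert-butoxycyclobut-3-ene-1,2-dione)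
Product: 6 2,3-di-tert-butoxy-4-hydroxy-4-[(2R)-2-hydroxytridecyl]cyclobut-2-en-1-one, via β-oxido alkyllithium 5 (not isolated)
Conditions: n-BuLi (1.0 equiv), THF, −78 °C; LiC10H8 (2.0 equiv, from Li and naphthalene in THF), −78 °C; then 4, −78 °C; aq. NH4Cl
Reagents that add atoms: none
Why: O-deprotonation followed by reductive chlorine–lithium exchange gives a β-oxido alkyllithium that should not β-eliminate at −78 °C (the leaving group would be Li2O), and organolithium 1,2-addition to one carbonyl of a squarate diester is the standard entry to 4-hydroxy-2,3-dialkoxycyclobutenones; the side-chain stereocentre is untouched and the new ring carbinol forms as both epimers, which is of no consequence.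

Step 3
Reactants: 6 2,3-di-tert-butoxy-4-hydroxy-4-[(2R)-2-hydroxytridecyl]cyclobut-2-en-1-one
Product: 7 (2R)-1-(2,3-di-tert-butoxy-1-hydroxy-4-oxocyclobut-2-en-1-yl)tridecan-2-yl acetate
Conditions: Ac2O, pyridine, DMAP (cat.), CH2Cl2, 0 °C
Reagents that add atoms: acetic anhydride, CC(=O)OC(C)=O
Why: Standard acylation in which the secondary alcohol should react far faster than the hindered tertiary ring carbinol (a tertiary acetate, if formed, would ionise to the same product in step 4); the acetate is that of the target and also keeps this oxygen from trapping the ketene of step 7.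

Step 4
Reactants: 7 (2R)-1-(2,3-di-tert-butoxy-1-hydroxy-4-oxocyclobut-2-en-1-yl)tridecan-2-yl acetate
Product: 8 (2R)-1-(2-tert-butoxy-3,4-dioxocyclobut-1-en-1-yl)tridecan-2-yl acetate
Conditions: (CF3CO)2O, 2,6-lutidine, CH2Cl2, −78 to 0 °C; aq. NaHCO3
Reagents that add atoms: none
Why: Trifluoroacetylation and ionisation of the tertiary carbinol should give a dialkoxycyclobutenyl cation that loses the tert-butyl group of the remote oxygen as isobutene (squarate-adduct to cyclobutenedione rearrangement), leaving the alkyl group on the ring C=C next to one remaining tert-butoxy vinylogous ester, which the buffer protects from acidolysis.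

Step 5
Reactants: 9 chloroacetaldehyde dimethyl acetal (2-chloro-1,1-dimethoxyethane)
Product: 11 methoxyethyne, via sodium methoxyacetylide 10 (not isolated)
Conditions: NaNH2 (3.2 equiv), liq. NH3, −33 °C; sat. aq. NaCl, −70 °C; distil (bp about 23 °C), store cold in THF
Reagents that add atoms: none
Why: Twofold β-elimination (methanol, then HCl) with sodium amide should give the acetylide, which is protonated on quench so that the volatile ynol ether distils out; this is a known type of ynol ether preparation.

Step 6
Reactants: 8 (2R)-1-(2-tert-butoxy-3,4-dioxocyclobut-1-en-1-yl)tridecan-2-yl acetate; 11 methoxyethyne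
Product: 13 (2R)-1-[2-tert-butoxy-3-hydroxy-3-(methoxyethynyl)-4-oxocyclobut-1-en-1-yl]tridecan-2-yl acetate, via lithium methoxyacetylide 12 (not isolated)
Conditions: 11, n-BuLi, THF, −78 °C; then 8, −78 °C; aq. NH4Cl at −78 °C; used crude after filtration through Et3N-treated silica
Reagents that add atoms: none
Why: Lithium acetylides add at −78 °C to the ketone-like carbonyl of a 3-alkyl-4-alkoxycyclobutenedione (the one next to the alkoxy-bearing carbon) and not to the vinylogous-ester carbonyl or the far less electrophilic acetate, which places the alkynyl carbinol next to C–OtBu as the ring expansion requires; the new carbinol carbon forms as both epimers and is destroyed in step 7.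

Step 7
Reactants: 13 (2R)-1-[2-tert-butoxy-3-hydroxy-3-(methoxyethynyl)-4-oxocyclobut-1-en-1-yl]tridecan-2-yl acetate
Product: 16 (2R)-1-(2-tert-butoxy-5-methoxy-3,6-dioxocyclohexa-1,4-dien-1-yl)tridecan-2-yl acetate, via enynylketene 14 (not isolated), via aryl diradical 15 (not isolated)
Conditions: PhMe (0.01 M, degassed), 110 °C
Reagents that add atoms: none
Why: On heating, the cyclobutenone should undergo conrotatory 4π-electrocyclic opening of the C(=O)–C(OH) ring bond, with the hydroxyl rotating outward and the alkynyl group inward, to give the (Z)-enynylketene 14. The ketene carbon then bonds to the distal, methoxy-bearing alkyne carbon, closing the six-membered ring by C–C bond formation across the ene-yne-ketene unit (the ketene analogue of a Myers–Saito cycloaromatisation) to give the phenoxyl/σ-aryl diradical 15, which takes the hydroxyl hydrogen onto the aryl radical carbon and so becomes the quinone. The closest known reaction type is the Moore rearrangement of 4-alkynyl-4-hydroxycyclobutenones to 1,4-benzoquinones. No new stereocentre is formed: the ring carbinol carbon becomes a quinone carbonyl and the acetoxy-bearing carbon takes no part. The step needs six- over five-membered closure (quinone, not alkylidenecyclopentenedione), which alkyl- and alkoxy-substituted alkynes favour in this rearrangement, unlike aryl, silyl or ester substituents. It also needs a single substitution pattern, which the connectivity of 13 fixes: alkyl next to the ketene-derived carbonyl, tert-butoxy next to the former carbinol carbon, H and OMe from the alkyne.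

Step 8
Reactants: 16 (2R)-1-(2-tert-butoxy-5-methoxy-3,6-dioxocyclohexa-1,4-dien-1-yl)tridecan-2-yl acetate
Product: 17 (2R)-1-(2-hydroxy-5-methoxy-3,6-dioxocyclohexa-1,4-dien-1-yl)tridecan-2-yl acetate
Conditions: CF3CO2H, CH2Cl2, 0 °C to rt
Reagents that add atoms: none
Why: Acidolysis of the tert-butyl vinylogous ester (E1 loss of isobutene) should free the 2-hydroxyquinone, while the methyl vinylogous ester and the secondary acetate are inert to anhydrous acid at this temperature.

**Compound list**
1 | decylmagnesium bromide | CCCCCCCCCC[Mg]Br | starting material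
2 | (R)-epichlorohydrin | ClC[C@H]1CO1 | starting material
3 | (2R)-1-chlorotridecan-2-ol | CCCCCCCCCCC[C@@H](O)CCl | intermediate
4 | di-tert-butyl squarate (3,4-di-tert-butoxycyclobut-3-ene-1,2-dione) | CC(C)(C)OC1=C(OC(C)(C)C)C(=O)C1=O | starting material
5 | lithium (2S)-1-lithiotridecan-2-olate, the β-oxido alkyllithium (same spatial arrangement as 3; the descriptor changes only because C1 now ranks below C3) | CCCCCCCCCCC[C@@H](O[Li])C[Li] | intermediate
6 | 2,3-di-tert-butoxy-4-hydroxy-4-[(2R)-2-hydroxytridecyl]cyclobut-2-en-1-one (both epimers at the ring carbinol) | CCCCCCCCCCC[C@@H](O)CC1(O)C(OC(C)(C)C)=C(OC(C)(C)C)C1=O | intermediate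
7 | (2R)-1-(2,3-di-tert-butoxy-1-hydroxy-4-oxocyclobut-2-en-1-yl)tridecan-2-yl acetate (both epimers at the ring carbinol) | CCCCCCCCCCC[C@H](CC1(O)C(OC(C)(C)C)=C(OC(C)(C)C)C1=O)OC(C)=O | intermediate
8 | (2R)-1-(2-tert-butoxy-3,4-dioxocyclobut-1-en-1-yl)tridecan-2-yl acetate | CCCCCCCCCCC[C@H](CC1=C(OC(C)(C)C)C(=O)C1=O)OC(C)=O | intermediate
9 | chloroacetaldehyde dimethyl acetal | COC(CCl)OC | starting material
10 | sodium methoxyacetylide | [Na+].[C-]#COC | intermediate
11 | methoxyethyne | C#COC | intermediate
12 | lithium methoxyacetylide | [Li]C#COC | intermediate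
13 | (2R)-1-[2-tert-butoxy-3-hydroxy-3-(methoxyethynyl)-4-oxocyclobut-1-en-1-yl]tridecan-2-yl acetate (both epimers at the ring carbinol) | CCCCCCCCCCC[C@H](CC1=C(OC(C)(C)C)C(O)(C#COC)C1=O)OC(C)=O | intermediate
14 | (Z)-enynylketene: (2R)-4-tert-butoxy-5-hydroxy-7-methoxy-3-(oxomethylidene)hept-4-en-6-yn-2-yl unit carrying the undecyl chain, i.e. the ring-opened form of 13 | CCCCCCCCCCC[C@H](CC(=C=O)/C(OC(C)(C)C)=C(/O)C#COC)OC(C)=O | intermediate
15 | aryl diradical: 2-[(2R)-2-acetoxytridecyl]-3-tert-butoxy-4-hydroxy-6-methoxyphenoxyl with a σ-radical at C5 | CCCCCCCCCCC[C@H](Cc1c([O])c(OC)[c]c(O)c1OC(C)(C)C)OC(C)=O | intermediate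
16 | (2R)-1-(2-tert-butoxy-5-methoxy-3,6-dioxocyclohexa-1,4-dien-1-yl)tridecan-2-yl acetate | CCCCCCCCCCC[C@H](CC1=C(OC(C)(C)C)C(=O)C=C(OC)C1=O)OC(C)=O | intermediate
17 | (2R)-1-(2-hydroxy-5-methoxy-3,6-dioxocyclohexa-1,4-dien-1-yl)tridecan-2-yl acetate | CCCCCCCCCCC[C@H](CC1=C(O)C(=O)C=C(OC)C1=O)OC(C)=O | target

**Step count and risks**
Total steps: 8. Longest linear sequence: 7 (steps 1, 2, 3, 4, 6, 7, 8); step 5 is a one-step side branch.

Steps most likely to fail:

1. Step 7. The enynylketene may close onto the proximal alkyne carbon (five-membered ring, ending in an alkylidenecyclopentenedione), or the tert-butyl group may be lost thermally before ring opening. The fallback sets out from 13 and changes the ring-forming event from a diradical closure to a closed-shell electrocyclisation. Semi-hydrogenation of the ynol ether (H2, Pd/CaCO3 poisoned with Pb(OAc)2, quinoline, EtOAc) should give (2R)-1-{2-tert-butoxy-3-hydroxy-3-[(Z)-2-methoxyethenyl]-4-oxocyclobut-1-en-1-yl}tridecan-2-yl acetate F4. Heating in toluene then opens the four-membered ring to a dienylketene, whose 6π-electrocyclisation can only give the six-membered ring; tautomerisation gives (2R)-1-(2-tert-butoxy-3,6-dihydroxy-5-methoxyphenyl)tridecan-2-yl acetate F5. Oxidation with Ag2O in Et2O returns to the route at 16.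

2. Step 6. The acetylide may deprotonate the activated ring–CH2 (with loss of acetate) or attack the acetate, and the acid-labile ynol ether carbinol or the volatile, polymerisable methoxyethyne may decompose on handling. The fallback sets out from 8 and brings the methoxy group in after the ring expansion. Ethynylmagnesium bromide (HC≡CMgBr, THF, −78 °C) should give (2R)-1-(2-tert-butoxy-3-ethynyl-3-hydroxy-4-oxocyclobut-1-en-1-yl)tridecan-2-yl acetate F2. Moore rearrangement of F2 (PhMe, 110 °C) should give (2R)-1-(2-tert-butoxy-3,6-dioxocyclohexa-1,4-dien-1-yl)tridecan-2-yl acetate F3. Conjugate addition of methanol (ZnCl2, MeOH, air reoxidising the hydroquinone adduct) should occur at the unsubstituted carbon β to the carbonyl that is not deactivated by the tert-butoxy group, which is the carbon that carries OMe in 16, where the fallback rejoins the route.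

3. Step 2. The β-oxido alkyllithium may β-eliminate to 1-tridecene, or residual naphthalenide may transfer an electron to the squarate in competition with 1,2-addition. The fallback sets out from 3 and changes how the carbon nucleophile is made, from electron transfer to halogen–lithium exchange, so that no radical anion is in the flask when the squarate is added. Finkelstein exchange (NaI, 2-butanone, reflux) should give (2R)-1-iodotridecan-2-ol F1. Treatment with t-BuLi (3.1 equiv, Et2O–pentane, −78 °C: O-deprotonation, then iodine–lithium exchange) generates 5, and addition of 4 returns to the route at 6.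

**Further compounds**
F1 | step 2 | (2R)-1-iodotridecan-2-ol | CCCCCCCCCCC[C@@H](O)CI
F2 | step 6 | (2R)-1-(2-tert-butoxy-3-ethynyl-3-hydroxy-4-oxocyclobut-1-en-1-yl)tridecan-2-yl acetate | CCCCCCCCCCC[C@H](CC1=C(OC(C)(C)C)C(O)(C#C)C1=O)OC(C)=O
F3 | step 6 | (2R)-1-(2-tert-butoxy-3,6-dioxocyclohexa-1,4-dien-1-yl)tridecan-2-yl acetate | CCCCCCCCCCC[C@H](CC1=C(OC(C)(C)C)C(=O)C=CC1=O)OC(C)=O
F4 | step 7 | (2R)-1-{2-tert-butoxy-3-hydroxy-3-[(Z)-2-methoxyethenyl]-4-oxocyclobut-1-en-1-yl}tridecan-2-yl acetate | CCCCCCCCCCC[C@H](CC1=C(OC(C)(C)C)C(O)(/C=C\OC)C1=O)OC(C)=O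
F5 | step 7 | (2R)-1-(2-tert-butoxy-3,6-dihydroxy-5-methoxyphenyl)tridecan-2-yl acetate | CCCCCCCCCCC[C@H](Cc1c(OC(C)(C)C)c(O)cc(OC)c1O)OC(C)=O
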